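**Plan**
- Retrosynthesis: the C5 O–CH3 bond is cut last. Before it, three bonds of the chromone are cut at once: C4a–C5 and C4a–C8a of ring A, and O1–C2 of ring C.
- Enabling feature: C5, C6, C7, C8 and C8a of ring A, with their three oxygens and two C-methyl groups, are a 2,4-dimethyl-3-oxoglutarate in disguise. Held as the symmetric 2,6-dimethoxy-3,5-dimethyl-4-pyranone, this unit lacks only C4a.
- C4a comes as the methyl carbon of an alkynyl methyl ketone that already carries C4, C3, C2 and the C25 chain.
- Forward: the pyranone (three steps from dimethyl 3-oxopentanedioate) and the ynone (three steps from 1-hexacosanol) are joined. Ring A forms first (addition, ring opening, Claisen closure), ring C second (oxa-Michael closure), and a demethylation ends the route.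
- Stereochemistry: the target has no stereocentre and no stereogenic double bond, so none has to be set.

Key step: step 7

Assumption: the C-methylated keto diester is carried as a mixture of diastereomers and enol forms (both centres become sp2 on cyclisation), and the ring-opened intermediate of the key step is drawn in the alkene geometry able to cyclise, since its push–pull double bond should equilibrate in base.

**Route**

Step 1
Reactants: 1 dimethyl 3-oxopentanedioate
Product: 2 dimethyl 2,4-dimethyl-3-oxopentanedioate (mixture of diastereomers)
Conditions: MeI (2.2 equiv), K2CO3, acetone, reflux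
Reagents that add atoms: iodomethane, CI
Why: Each methylene of the β-keto diester is doubly activated, so K2CO3 should generate the stabilised enolate on either side and SN2 C-alkylation (malonate-type enolate alkylation) should place one methyl group at C2 and one at C4.

Step 2
Reactants: 2 dimethyl 2,4-dimethyl-3-oxopentanedioate
Product: 3 4-hydroxy-6-methoxy-3,5-dimethyl-2H-pyran-2-one
Conditions: oleum (H2SO4 with 20% SO3), 0 °C to rt; poured on ice
Reagents that add atoms: none
Why: In the strong acid one ester is activated as an acylium-type electrophile and should be captured by the carbonyl oxygen of the other ester, an acid-mediated enol lactonisation (intramolecular O-acylation) that loses methanol and leaves the central ketone as the 4-enol.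

Step 3
Reactants: 3 4-hydroxy-6-methoxy-3,5-dimethyl-2H-pyran-2-one
Product: 4 2,6-dimethoxy-3,5-dimethyl-4H-pyran-4-one
Conditions: MeOTf, CH2Cl2, rt; aq. NaHCO3
Reagents that add atoms: methyl trifluoromethanesulfonate, COS(=O)(=O)C(F)(F)F
Why: The hard electrophile should alkylate the most basic oxygen, the lactone carbonyl, and proton loss then gives the symmetric 4-pyranone, which is the established O-alkylation route from 4-hydroxy-2-pyranones to 2-methoxy-4-pyranones.

Step 4
Reactants: 5 1-hexacosanol
Product: 6 hexacosanal
Conditions: TEMPO (cat.), PhI(OAc)2, CH2Cl2, 35 °C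
Reagents that add atoms: none
Why: The TEMPO/PhI(OAc)2 oxidation proceeds through the oxoammonium salt, should stop at the aldehyde, and runs in warm CH2Cl2, in which the waxy alcohol dissolves.

Step 5
Reactants: 6 hexacosanal
Product: 7 heptacos-1-yne
Conditions: dimethyl (1-diazo-2-oxopropyl)phosphonate, K2CO3, MeOH/THF 1:1, rt
Reagents that add atoms: dimethyl (1-diazo-2-oxopropyl)phosphonate, CC(=O)C(=[N+]=[N-])P(=O)(OC)OC
Why: In this Seyferth–Gilbert homologation (Ohira–Bestmann variant) methanolysis of the reagent frees the diazomethylphosphonate anion, which adds to the aldehyde and, after loss of dimethyl phosphate and N2 and a 1,2-hydride shift, should give the terminal alkyne with one carbon added, THF keeping the aldehyde in solution.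

Step 6
Reactants: 7 heptacos-1-yne
Product: 9 nonacos-3-yn-2-one, via lithium heptacos-1-yn-1-ide 8 (not isolated)
Conditions: n-BuLi, THF, 0 °C; then MeC(O)N(OMe)Me, 0 °C to rt; cold 1 M HCl
Reagents that add atoms: N-methoxy-N-methylacetamide, CC(=O)N(C)OC
Why: Acylation of the acetylide with the Weinreb amide (Weinreb ketone synthesis) should stop at the ketone because the chelated tetrahedral adduct survives until the acidic quench, which also protonates the released amine before it can add to the ynone.

Step 7
Reactants: 4 2,6-dimethoxy-3,5-dimethyl-4H-pyran-4-one; 9 nonacos-3-yn-2-one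
Product: 13 7-hydroxy-5-methoxy-6,8-dimethyl-2-pentacosyl-4H-chromen-4-one, via lithium nonacos-1-en-3-yn-2-olate 10 (not isolated), via ring-opened keto ester 11 (not isolated), via aryl ynone 12 (not isolated)
Conditions: LiN(SiMe3)2 (1.2 equiv), THF, −78 °C; then 4, −78 °C to rt; then MeOH, 60 °C; 1 M HCl work-up
Reagents that add atoms: none
Why: Proposed new method: the lithium enolate 10 should add in conjugate fashion to C2 of the vinylogous carbonate 4, the adduct should open by expelling the ring oxygen as a β-keto ester enolate to give 11, and proton transfer to the doubly activated methylene then permits a Claisen condensation on the freed methyl ester, loss of methoxide and tautomerisation to the aromatic aryl ynone 12, whose ortho phenoxide adds to the triple bond. The closest known reactions are the addition–elimination of lithiated carbon nucleophiles at C2 of 2-methoxy-4-pyranones, the base-mediated conversion of 2-pyranones and pyrylium salts into benzenes by carbon nucleophiles, and the Claisen cyclisation of 3,5,7-triketo esters to acylphloroglucinols. Ring A closes by a 6-exo-trig Claisen acylation (C4a–C8a, after the intermolecular C4a–C5 bond) and ring C by a 6-endo-dig oxa-Michael addition (O1–C2), and no stereocentre is created. Conjugate attack instead of 1,2-addition is expected because the C4 carbonyl is a doubly vinylogous carbonate, and the equivalence of C2 and C6 in 4 removes any regiochemical question. The step needs ring opening to compete with loss of methoxide from the first adduct; should methoxide leave instead, the warm methanolic stage lets LiOMe re-add at the same carbon and reopen the pyranone, so that both manifolds should drain through 11 into the irreversible aromatisation. Only the phenol ortho to the acyl group can close ring C, since the other ortho oxygen is a methyl ether, which fixes the 5-methoxy-7-hydroxy pattern of 13.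

Step 8
Reactants: 13 7-hydroxy-5-methoxy-6,8-dimethyl-2-pentacosyl-4H-chromen-4-one
Product: 14 5,7-dihydroxy-6,8-dimethyl-2-pentacosyl-4H-chromen-4-one
Conditions: BCl3 (3 equiv), CH2Cl2, 0 °C to rt; aqueous work-up
Reagents that add atoms: none
Why: BCl3 should chelate between the C4 carbonyl and the peri C5 oxygen and cleave that methyl ether by chloride attack on the methyl group, a chelation-directed Lewis acid ether cleavage well established for 5-methoxychromones that leaves the chromone, the chain and the C7 phenol untouched.

**Compound list**
1 | dimethyl 3-oxopentanedioate | COC(=O)CC(=O)CC(=O)OC | starting material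
2 | dimethyl 2,4-dimethyl-3-oxopentanedioate (mixture of diastereomers) | COC(=O)C(C)C(=O)C(C)C(=O)OC | intermediate
3 | 4-hydroxy-6-methoxy-3,5-dimethyl-2H-pyran-2-one | COc1oc(=O)c(C)c(O)c1C | intermediate
4 | 2,6-dimethoxy-3,5-dimethyl-4H-pyran-4-one | COc1oc(OC)c(C)c(=O)c1C | intermediate
5 | 1-hexacosanol | CCCCCCCCCCCCCCCCCCCCCCCCCCO | starting material
6 | hexacosanal | CCCCCCCCCCCCCCCCCCCCCCCCCC=O | intermediate
7 | heptacos-1-yne | CCCCCCCCCCCCCCCCCCCCCCCCCC#C | intermediate
8 | lithium heptacos-1-yn-1-ide | CCCCCCCCCCCCCCCCCCCCCCCCCC#C[Li] | intermediate
9 | nonacos-3-yn-2-one | CCCCCCCCCCCCCCCCCCCCCCCCCC#CC(C)=O | intermediate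
10 | lithium nonacos-1-en-3-yn-2-olate | CCCCCCCCCCCCCCCCCCCCCCCCCC#CC(=C)O[Li] | intermediate
11 | methyl (4E)-5-methoxy-2,4-dimethyl-3,7-dioxotetratriacont-4-en-8-ynoate (ring-opened keto ester, present as its lithium enolate) | COC(=O)C(C)C(=O)/C(C)=C(/OC)CC(=O)C#CCCCCCCCCCCCCCCCCCCCCCCCCCC | intermediate
12 | 1-(2,4-dihydroxy-6-methoxy-3,5-dimethylphenyl)octacos-2-yn-1-one (aryl ynone, present as its phenoxide) | CCCCCCCCCCCCCCCCCCCCCCCCCC#CC(=O)c1c(O)c(C)c(O)c(C)c1OC | intermediate
13 | 7-hydroxy-5-methoxy-6,8-dimethyl-2-pentacosyl-4H-chromen-4-one | CCCCCCCCCCCCCCCCCCCCCCCCCc1cc(=O)c2c(OC)c(C)c(O)c(C)c2o1 | intermediate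
14 | 5,7-dihydroxy-6,8-dimethyl-2-pentacosyl-4H-chromen-4-one | CCCCCCCCCCCCCCCCCCCCCCCCCc1cc(=O)c2c(O)c(C)c(O)c(C)c2o1 | target

**Step count**
Total: 8 steps. Longest linear sequence: 5 steps (steps 4, 5, 6, 7, 8 from 5; equally steps 1, 2, 3, 7, 8 from 1).

**Steps most likely to fail**

Step 7. The cascade may stall in three ways: loss of methoxide from the first adduct in place of ring opening, followed by deprotonation of the substituted pyranone to an anion that no longer opens; 1,2-addition at C4; or Michael oligomerisation of the ynone enolate. The fallback uses known chemistry and buys ring A instead of building it. It sets out from hexacosanal 6 and comes back at the target 14. Pinnick oxidation of 6 (NaClO2, NaH2PO4, 2-methyl-2-butene, t-BuOH/THF/H2O) should give hexacosanoic acid F1, and oxalyl chloride with catalytic DMF should give hexacosanoyl chloride F2. Commercial 1-(2,4,6-trihydroxyphenyl)ethanone is C-methylated twice (MeI, NaOMe, MeOH) to 1-(2,4,6-trihydroxy-3,5-dimethylphenyl)ethanone F3. Its lithium polyanion (LiN(SiMe3)2 in excess, THF, −78 °C) is C-acylated by F2 in a Claisen-type ketone acylation to 1-(2,4,6-trihydroxy-3,5-dimethylphenyl)octacosane-1,3-dione F4. Acid-catalysed cyclodehydration of this ortho-hydroxyaryl 1,3-diketone (H2SO4 in AcOH, 95 °C), the closing stage of a Baker–Venkataraman chromone synthesis, should give 14 directly, so step 8 is not needed.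

Step 5. Base-induced aldol self-condensation of the unbranched aldehyde may outrun the homologation, because the waxy substrate dissolves only slowly in the methanolic medium. The fallback sets out from 6 and comes back at the lithium acetylide 8. Corey–Fuchs olefination (CBr4, PPh3, CH2Cl2, 0 °C) should give 1,1-dibromoheptacos-1-ene F5. Treatment with n-BuLi (2.1 equiv, THF, −78 to 0 °C) should then give 8 by bromine–lithium exchange and Fritsch–Buttenberg–Wiechell rearrangement. This 8 is acylated as in step 6 to 9, so the whole sequence runs in aprotic solvents and 7 need not be isolated.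

Step 6. Metalation may be incomplete through aggregation of the long-chain acetylide, and the liberated N,O-dimethylhydroxylamine may add in conjugate fashion to the ynone during the quench. The fallback sets out from 7 (through 8) and comes back at 9. Addition of 8 to acetaldehyde (THF, −78 to 0 °C) should give racemic nonacos-3-yn-2-ol F6. Oxidation of this propargylic alcohol with MnO2 in CH2Cl2 (or Dess–Martin periodinane) should give 9 with no amine present, and the carbinol centre is removed in the same operation.

**Further compounds**
F1 | step 7 | hexacosanoic acid | CCCCCCCCCCCCCCCCCCCCCCCCCC(=O)O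
F2 | step 7 | hexacosanoyl chloride | CCCCCCCCCCCCCCCCCCCCCCCCCC(=O)Cl
F3 | step 7 | 1-(2,4,6-trihydroxy-3,5-dimethylphenyl)ethanone | CC(=O)c1c(O)c(C)c(O)c(C)c1O
F4 | step 7 | 1-(2,4,6-trihydroxy-3,5-dimethylphenyl)octacosane-1,3-dione | CCCCCCCCCCCCCCCCCCCCCCCCCC(=O)CC(=O)c1c(O)c(C)c(O)c(C)c1O
F5 | step 5 | 1,1-dibromoheptacos-1-ene | CCCCCCCCCCCCCCCCCCCCCCCCCC=C(Br)Br
F6 | step 6 | nonacos-3-yn-2-ol (racemic) | CCCCCCCCCCCCCCCCCCCCCCCCCC#CC(C)O
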